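Summer and winter look nearly the same, since winter holds twice the substrate of summer and runs through the same steps, yet we want to see why the two need not end alike.

    intermediate A → intermediate C (k1 = 1.3 × 10⁻⁴ s⁻¹)
    intermediate B → target (k2 = 1.1 × 10⁻⁴ s⁻¹)
    substrate ⇌ intermediate A (K3 = 0.16, k3 = 0.0020 s⁻¹)
    crystals ⇌ target, rate k4*(cs4 - [target]) while solid is left; crystals form when [target] > cs4 (cs4 = 6.9 mM, k4 = 0.037 s⁻¹)
    substrate ⇌ intermediate B (K5 = 0.18, k5 = 1.2 × 10⁻⁴ s⁻¹)
    intermediate C → side product (k6 = 8.6 × 10⁻⁵ s⁻¹)

| flask | substrate | time |
|---|---|---|
| dawn | 0.030 M | 2.0 h |
| summer | 0.060 M | 2.0 h |
| winter | 0.12 M | 2.0 h |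
| dusk | 0.25 M | 2.0 h |
| midnight | 0.50 M | 2.0 h |

- what is said of target includes crystals
- crystals is a solid; its amount is given per volume of the solution
- the concentration of target that is asked is that of its free form alone
- "hardly changes" means that all values lie within two and a half points (for a concentration: within two and a half percent of the largest)
- run time (dawn): 2.0 h

1. [target] (only what is free in solution) at the end for dawn, summer, winter, dusk, midnight, in this order
2. the shape of the row from first to last (rises all the way / hardly changes / falls, then rises / falls all the way / rises, then falls)

Every step ahead of the crystals is first order, so we reckon in fractions of the charge c. Substrate and intermediate A relax with a half-life of 0.797 min, far shorter than the 1.5 h of intermediate A on its way to intermediate C. This is a pre-equilibrium, with intermediate A at 0.16 times the substrate. Intermediate B falls back at 6.67 × 10⁻⁴ s⁻¹, faster than it goes on at 1.1 × 10⁻⁴ s⁻¹, so it settles at b = 0.155 times the substrate after a lag τ = 0.316 h, the reciprocal of the summed rates of that exchange.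

We now follow the fraction left in the pool of substrate, intermediate A and intermediate B. The pool leaks at λ = 0.104 h⁻¹, and since the way to target waits for intermediate B, we count the run less its lag, which puts our estimate of the fraction left at 84.0%. A share φ = 45.0% of the leak goes to target, which gives f = 7.19% of the charge as target at the end.

We carry the threshold charge c* = 0.0959 M, the solubility divided by f, which is the charge whose target just reaches solubility at the end. Summer makes 4.32 mM, less than the solubility 6.9 mM, and stays clear. Winter makes 8.63 mM, more than the solubility. Excess there relaxes with a half-life of 18.7 s, far shorter than the run, so free target stays close to 6.9 mM and a fraction f(1 − c*/c) of the charge becomes crystals. The small excess is production over k4, 0.147 mM at midnight, so we expect a row that keeps rising, though barely after winter.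

The forecast gives 0.00217 M, 0.00435 M, 0.00694 M, 0.00697 M and 0.00705 M, with the shape "rises all the way". Its summer value stands slightly above ours, and it says “the row keeps creeping up rather than truly levelling off”.

The simulation gives 0.00218 M, 0.00436 M, 0.00694 M, 0.00697 M and 0.00705 M, with the shape "rises all the way". Winter lies above c* by a factor of 1.25, so f(1 − c*/c) gives 1.44% against 1.49% of crystals at the end. Dusk, with 4.43% by the same sum, holds crystals at 4.48% of its charge.

The constants used here are those of an exercise; what happens was integrated by code.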